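**Plan**

- Retrosynthesis: the C2–O and C3–O bonds of the catechol are cut first, reading the arene as the doubly enolised form of a cyclohexene-1,2-dione that comes from a cis-diol. The ester C(=O)–O bond is cut next, then the C18–C19 bond of the iso-branched chain.
- Forward: octadecane-1,18-diol 1 → bromo alcohol 2; copper-catalysed coupling with isobutylmagnesium bromide 3 → C22 alcohol 4; benzoic acid 5 → Birch acid 6; 4 + 6 → dienyl ester 7 → diol 8 → (dione 9) → target 10. No ring is formed: the carbocycle of benzoic acid is dearomatised and later re-aromatised.
- Stereochemistry: the target has none. The three centres of 8 arise in relative sense only (syn addition, anti to the ester) and vanish on aromatisation.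
- Enabling feature: the hydroxyls on ring carbons C2 and C3, next to the ester-bearing C1, correspond to one C=C of a cyclohexa-2,5-diene-1-carboxylate. Its two alkenes are related by the mirror plane through C1 and C4, and the untouched C5=C6 alkene supplies the rest of the unsaturation.

Key step: step 5

Remark: the Grignard partner of step 2 is taken as the purchased ether solution; the target is achiral, so configuration matters only transiently.

**Route**

Step 1
Reactants: 1 octadecane-1,18-diol
Product: 2 18-bromooctadecan-1-ol
Conditions: 48% aq. HBr (1.2 equiv), toluene, reflux
Reagents that add atoms: hydrogen bromide, Br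
Why: SN2 substitution of one protonated primary hydroxyl by bromide in the two-phase HBr/toluene system, a standard monobromination of α,ω-diols in which the less polar bromo alcohol is drawn into toluene and so should largely escape a second substitution.

Step 2
Reactants: 2 18-bromooctadecan-1-ol; 3 isobutylmagnesium bromide
Product: 4 20-methylhenicosan-1-ol
Conditions: 3 (2.5 equiv), Li2CuCl4 (3 mol%), THF, −20 °C → rt; aq. NH4Cl
Reagents that add atoms: none
Why: Copper-catalysed sp3–sp3 cross-coupling of a primary alkyl bromide with a primary alkyl Grignard reagent, in which one equivalent of 3 is spent on the hydroxyl proton (the magnesium alkoxide is a spectator) and the rest displaces bromide through an alkylcuprate to form the C18–C19 bond.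

Step 3
Reactants: 5 benzoic acid
Product: 6 cyclohexa-2,5-diene-1-carboxylic acid
Conditions: Na, NH3(l), EtOH, −78 → −33 °C; NH4Cl; cold aq. HCl, product kept cold under Ar
Reagents that add atoms: none
Why: Birch reduction, in which the benzoate takes up two electrons and is protonated at the ipso and para carbons because the carboxylate stabilises charge at C1, giving the non-conjugated 1,4-dihydro acid.

Step 4
Reactants: 6 cyclohexa-2,5-diene-1-carboxylic acid; 4 20-methylhenicosan-1-ol
Product: 7 20-methylhenicosyl cyclohexa-2,5-diene-1-carboxylate
Conditions: EDC·HCl (1.3 equiv), DMAP (0.1 equiv), CH2Cl2, 0 °C → rt, Ar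
Reagents that add atoms: none
Why: Steglich esterification, in which the carbodiimide turns 6 into an O-acylisourea that DMAP relays to the primary alcohol, under cold and nearly neutral conditions so that the skipped diene should neither move into conjugation nor re-aromatise.

Step 5
Reactants: 7 20-methylhenicosyl cyclohexa-2,5-diene-1-carboxylate
Product: 8 racemic 20-methylhenicosyl 2,3-cis-dihydroxycyclohex-5-ene-1-carboxylate, both hydroxyls trans to the ester ((1S,2R,3S) enantiomer drawn)
Conditions: OsO4 (2 mol%), NMO (1.0 equiv), THF/acetone/H2O, 0 °C → rt; aq. Na2SO3
Reagents that add atoms: osmium tetroxide, O=[Os](=O)(=O)=O (delivers both oxygens to carbon); N-methylmorpholine N-oxide, C[N+]1([O-])CCOCC1 (stoichiometric oxygen source); water, O (hydrolysis of the osmate ester)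
Why: Upjohn dihydroxylation: OsO4 adds across one ring alkene of 7 in a concerted [3+2] cycloaddition to give a cyclic osmate ester of hexavalent osmium, water releases the diol and NMO returns the metal to octavalent OsO4, so the C2–O and C3–O bonds form together on one face. The closest known reaction type is the OsO4/NMO mono-dihydroxylation of Birch-derived cyclohexa-1,4-dienes to cyclohex-4-ene-cis-1,2-diols. No ring is closed; the six-membered carbocycle is carried through unchanged. Of the three new stereocentres, C2 and C3 are cis because both oxygens come from the same osmium centre, and both should lie anti to the C1 ester because the reagent approaches the face of the nearly flat diene that the ester does not shield; the product is racemic and a syn by-product would serve equally, since step 6 removes all three centres. The selectivity that matters is single against double dihydroxylation, which one equivalent of NMO, the twofold statistical advantage of the diene and the inductive deactivation of the remaining C5=C6 alkene by the new hydroxyls should secure, with unreacted 7 recoverable. Regiochemistry does not arise, because the mirror plane through C1 and C4 makes the two alkenes of 7 equivalent.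

Step 6
Reactants: 8 racemic 20-methylhenicosyl 2,3-cis-dihydroxycyclohex-5-ene-1-carboxylate
Product: 10 gentiside A (20-methylhenicosyl 2,3-dihydroxybenzoate), via cyclohexene-2,3-dione ester 9 (not isolated)
Conditions: DMSO, (CF3CO)2O, CH2Cl2, −78 °C; then Et3N, −78 °C → rt; aq. NH4Cl work-up under Ar
Reagents that add atoms: none
Why: Swern oxidation in its trifluoroacetic anhydride variant, the one established for converting cyclic cis-1,2-diols into 1,2-diones without C–C cleavage: both carbinols become alkoxysulfonium ions before the base is added, their collapse gives ene-dione 9, and 9 is the keto tautomer of the catechol, so enolisation of the C2 carbonyl toward C1 and of the C3 carbonyl toward C4 should aromatise the ring and erase the stereocentres of 8.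

**Compound list**

1 | octadecane-1,18-diol | OCCCCCCCCCCCCCCCCCCO | starting material
2 | 18-bromooctadecan-1-ol | OCCCCCCCCCCCCCCCCCCBr | intermediate
3 | isobutylmagnesium bromide (commercial solution in Et2O) | CC(C)C[Mg]Br | starting material
4 | 20-methylhenicosan-1-ol | CC(C)CCCCCCCCCCCCCCCCCCCO | intermediate
5 | benzoic acid | O=C(O)c1ccccc1 | starting material
6 | cyclohexa-2,5-diene-1-carboxylic acid | O=C(O)C1C=CCC=C1 | intermediate
7 | 20-methylhenicosyl cyclohexa-2,5-diene-1-carboxylate | CC(C)CCCCCCCCCCCCCCCCCCCOC(=O)C1C=CCC=C1 | intermediate
8 | racemic 20-methylhenicosyl 2,3-cis-dihydroxycyclohex-5-ene-1-carboxylate, hydroxyls trans to the ester, (1S,2R,3S) enantiomer drawn | CC(C)CCCCCCCCCCCCCCCCCCCOC(=O)[C@@H]1[C@@H](O)[C@@H](O)CC=C1 | intermediate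
9 | 20-methylhenicosyl 2,3-dioxocyclohex-5-ene-1-carboxylate (C1 configurationally labile, not isolated) | CC(C)CCCCCCCCCCCCCCCCCCCOC(=O)C1C=CCC(=O)C1=O | intermediate
10 | gentiside A, 20-methylhenicosyl 2,3-dihydroxybenzoate | CC(C)CCCCCCCCCCCCCCCCCCCOC(=O)c1cccc(O)c1O | target

**Step count and risks**

Total step count: 6. Longest linear sequence: 5 steps (steps 1, 2, 4, 5, 6).

Steps most likely to fail:

1. Step 6. An activated hydroxyl may be eliminated instead of oxidised, which would cost one ring oxygen and lead to a monophenol. The freshly formed catechol may also be captured by residual activated DMSO (ortho-methylthiomethylation) or be oxidised by air under base. Fallback: from 8, IBX (about 3 equiv) in DMSO/THF at rt places no leaving group on oxygen and is known to carry 1,2-diols to 1,2-diones. It would take the diol through 9 and, because IBX also oxidises catechols, on to the ortho-quinone 20-methylhenicosyl 5,6-dioxocyclohexa-1,3-diene-1-carboxylate F1. Aqueous Na2S2O4 added to the same flask would reduce this back, rejoining the route at 10.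

2. Step 5. Material may be lost to double dihydroxylation of the diene, or turnover may be slow because the waxy ester dissolves poorly in the aqueous medium. Fallback: from 7, Prilezhaev mono-epoxidation with one equivalent of mCPBA (NaHCO3, CH2Cl2, 0 °C) would give the epoxide 20-methylhenicosyl 7-oxabicyclo[4.1.0]hept-3-ene-2-carboxylate F2. Acid-catalysed hydrolysis (cat. HClO4, THF/H2O) would open it to the trans-diol 20-methylhenicosyl 2,3-trans-dihydroxycyclohex-5-ene-1-carboxylate F3. The configuration at C2 and C3 is erased on oxidation, so this diol under the conditions of step 6 would rejoin the route at dione 9 and hence 10.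

3. Step 4. The skipped diene may migrate into conjugation with the carbonyl through the acidified C1–H of the acyl-activated species, or the ring may re-aromatise in air during coupling. Fallback: from 6 and 4, Mitsunobu esterification (PPh3, DIAD, THF, 0 °C) activates the alcohol instead of the acid, so the carboxylate acts only as a nucleophile and no acyl-activated species forms. It leads directly to 7 and makes no new compound (F0).

**Further compounds**

F1 | step 6 | 20-methylhenicosyl 5,6-dioxocyclohexa-1,3-diene-1-carboxylate | CC(C)CCCCCCCCCCCCCCCCCCCOC(=O)C1=CC=CC(=O)C1=O
F2 | step 5 | 20-methylhenicosyl 7-oxabicyclo[4.1.0]hept-3-ene-2-carboxylate (racemic, epoxide anti to the ester drawn) | CC(C)CCCCCCCCCCCCCCCCCCCOC(=O)[C@@H]1C=CC[C@H]2O[C@@H]12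
F3 | step 5 | 20-methylhenicosyl 2,3-trans-dihydroxycyclohex-5-ene-1-carboxylate (racemic, one diastereomer drawn) | CC(C)CCCCCCCCCCCCCCCCCCCOC(=O)[C@@H]1C=CC[C@H](O)[C@H]1O
F0 | step 4 | none | none
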